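**Plan**

1. Retrosynthesis: after the four benzyl ethers, both pyranone rings are opened at their acyl–Cα bonds (C4'–C3' first, then C4–C3). This turns the 3,3'-biflavanone into a C2-symmetric dialdehyde whose C3–C3' unit is an alkyne. The two aryl–O bonds (SNAr) and the two carbinol–alkyne C–C bonds (alkynylation) are cut next, one arm at a time.
2. Enabling feature: the 1,4-diketone O=C4–C3–C3'–C4'=O spans the two pyranone rings. Each C3 is α to its own C4 and β to the other, and each is tied through C2–O1 to the arene that carries the acyl carbon. A C3≡C3' alkyne can therefore take up two tethered acyl anion equivalents in turn.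
3. Forward: asymmetric alkynylation of 4-(benzyloxy)benzaldehyde, desilylation and SNAr give the first aryl propargyl ether; its terminal alkyne is added to a second molecule of the aldehyde and a second SNAr attaches the other arm; nitrile reduction gives the dialdehyde; one carbene-catalysed cascade (alkyne hydroacylation, then Stetter addition) closes both pyranone rings, the first closure creating the enone that the second needs; hydrogenolysis frees the four phenols.
4. Stereochemistry: C2 and C2' come from the two ligand-controlled alkynylations and pass through the SNAr steps with retention. C3 and C3' are set in the cascade and, being α to ketones, settle as 2,3-trans in each ring. With both C2 centres fixed as R, only the C2-symmetric (2R,3S,2'R,3'S) isomer can result.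

Key step: step 7

Assumption: (R,R)-ProPhenol is taken to deliver the carbinol configuration drawn in steps 1 and 4; if the sense of induction is the opposite, the (S,S)-ligand is used in both steps.

**Step 1**
Reactants: 1 4-(benzyloxy)benzaldehyde; 2 ethynyltrimethylsilane
Product: 3 (S)-1-[4-(benzyloxy)phenyl]-3-(trimethylsilyl)prop-2-yn-1-ol
Conditions: (R,R)-ProPhenol (10 mol%), Me2Zn (3 equiv), Ph3P=O (20 mol%), toluene, 4 °C; aq. NH4Cl
Reagents that add atoms: none
Why: Catalytic asymmetric alkynylation of an aryl aldehyde, in which the dinuclear zinc alkoxide catalyst formed from Me2Zn and (R,R)-ProPhenol binds aldehyde and alkynylzinc together and delivers the alkynyl group to one carbonyl face, setting the carbinol centre under ligand control.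

**Step 2**
Reactants: 3 (S)-1-[4-(benzyloxy)phenyl]-3-(trimethylsilyl)prop-2-yn-1-ol
Product: 4 (R)-1-[4-(benzyloxy)phenyl]prop-2-yn-1-ol
Conditions: K2CO3 (0.2 equiv), MeOH, rt
Reagents that add atoms: none
Why: Base-catalysed methanolysis of the C(sp)–Si bond (protodesilylation) leaves the carbinol centre untouched; the descriptor changes only because ethynyl ranks below aryl.

**Step 3**
Reactants: 4 (R)-1-[4-(benzyloxy)phenyl]prop-2-yn-1-ol; 5 4-(benzyloxy)-2-fluorobenzonitrile
Product: 6 4-(benzyloxy)-2-{[(1R)-1-[4-(benzyloxy)phenyl]prop-2-yn-1-yl]oxy}benzonitrile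
Conditions: KN(SiMe3)2 (1.0 equiv), THF, −78 °C; then 5 (1.1 equiv), −78 °C to 0 °C; aq. NH4Cl
Reagents that add atoms: none
Why: Nucleophilic aromatic substitution (SNAr) of the fluoride ortho to the nitrile by the potassium alkoxide, which forms in preference to the acetylide with one equivalent of base; the carbinol C–O bond is not broken, so the centre is retained, and a nitrile (unlike an aldehyde) cannot accept hydride from the alkoxide.

**Step 4**
Reactants: 6 4-(benzyloxy)-2-{[(1R)-1-[4-(benzyloxy)phenyl]prop-2-yn-1-yl]oxy}benzonitrile; 1 4-(benzyloxy)benzaldehyde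
Product: 7 4-(benzyloxy)-2-{[(1S,4S)-1,4-bis[4-(benzyloxy)phenyl]-4-hydroxybut-2-yn-1-yl]oxy}benzonitrile
Conditions: 6 (1.0 equiv), Me2Zn (2.0 equiv), (R,R)-ProPhenol (20 mol%), Ph3P=O (40 mol%), toluene, rt; then 1 (1.5 equiv), 4 °C; aq. NH4Cl
Reagents that add atoms: none
Why: Second asymmetric alkynylation with the same dinuclear zinc catalyst, now with an alkyne that carries no free hydroxyl and whose nitrile and aryl ether are inert to Me2Zn; the new carbinol centre is set by the ligand as in step 1, the existing centre at the far end of the linear alkyne should have little influence, any wrong-sense addition ends in the separable (1S,4R) diastereomer, and the C1 descriptor changes from R to S only because the now internal alkynyl group outranks aryl.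

**Step 5**
Reactants: 7 4-(benzyloxy)-2-{[(1S,4S)-1,4-bis[4-(benzyloxy)phenyl]-4-hydroxybut-2-yn-1-yl]oxy}benzonitrile; 5 4-(benzyloxy)-2-fluorobenzonitrile
Product: 8 2,2'-{[(1S,4S)-1,4-bis[4-(benzyloxy)phenyl]but-2-yne-1,4-diyl]bis(oxy)}bis[4-(benzyloxy)benzonitrile]
Conditions: KN(SiMe3)2 (1.0 equiv), THF, −78 °C; then 5 (1.2 equiv), −78 °C to 0 °C; aq. NH4Cl
Reagents that add atoms: none
Why: Second SNAr of an ortho-cyano aryl fluoride by the potassium alkoxide; the carbinol C–O bond is not broken, so C4 is retained, and the low temperature and equimolar base are chosen so that arylation outruns base-mediated redox isomerisation of the propargylic alkoxide.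

**Step 6**
Reactants: 8 2,2'-{[(1S,4S)-1,4-bis[4-(benzyloxy)phenyl]but-2-yne-1,4-diyl]bis(oxy)}bis[4-(benzyloxy)benzonitrile]
Product: 9 2,2'-{[(1S,4S)-1,4-bis[4-(benzyloxy)phenyl]but-2-yne-1,4-diyl]bis(oxy)}bis[4-(benzyloxy)benzaldehyde]
Conditions: i-Bu2AlH (3 equiv), CH2Cl2, −78 °C; then aq. potassium sodium tartrate (KNaC4H4O6), rt
Reagents that add atoms: water, O
Why: Partial reduction of each nitrile by DIBAL-H stops at the N-aluminio aldimine at low temperature and hydrolysis on work-up gives the aldehyde; alkyne, ethers and both stereocentres are inert.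

**Step 7**
Reactants: 9 2,2'-{[(1S,4S)-1,4-bis[4-(benzyloxy)phenyl]but-2-yne-1,4-diyl]bis(oxy)}bis[4-(benzyloxy)benzaldehyde]
Product: 11 (2R,3S,2'R,3'S)-7,7'-bis(benzyloxy)-2,2'-bis[4-(benzyloxy)phenyl]-[3,3'-bichromane]-4,4'-dione, via (E)-3-alkylidene flavanone aldehyde 10 (not isolated)
Conditions: 3-mesityl-5,6,7,8-tetrahydro-4H-cyclohepta[d]thiazol-3-ium perchlorate (20 mol%), K2CO3 (40 mol%), THF (0.02 M), 70 °C; then DBU (0.1 equiv), CH2Cl2, 0 °C
Reagents that add atoms: none
Why: Proposed new method: the thiazol-2-ylidene converts one formyl group into a Breslow intermediate that adds to the proximal alkyne carbon with concerted proton transfer to the distal one (Conia-ene-like syn hydroacylation, 6-exo-dig closure of the first pyranone ring) to give the (E)-enone 10, and the Breslow intermediate of the second formyl group then adds to the β-carbon of that exocyclic enone (Stetter addition, 6-exo-trig closure of the second pyranone ring through its C3'–C4' bond), after which the enol of the first ring is protonated at C3. The closest known reactions are the carbene-catalysed intramolecular hydroacylation of unactivated alkynes in 2-(propargyloxy)benzaldehydes and the intramolecular Stetter reaction of salicylaldehyde-tethered α-substituted enones; they have not been run in sequence on one alkyne that carries an aldehyde arm at each end. C2 and C2' are carried in from 9; C3' is set in the Stetter closure under control of C2', because allylic 1,3-strain in the trisubstituted enone holds the C2'–H bond in the alkene plane and this conformer leads to the 2',3'-trans ring; C3 is set by protonation of the enol. Both C3 centres are α to a ketone, so the DBU treatment is expected to bring any epimer to the 2,3-trans,2',3'-trans isomer, the only all-equatorial one open to a compound with fixed (2R,2'R) centres. The step needs the alkyne to be acylated before aryloxide is lost from the propargylic position and the second closure to outrun migration of the exocyclic double bond into the ring; the concerted proton transfer avoids a free vinyl anion, the six-membered intramolecular Stetter closure should be fast, and the C2 symmetry of 9 ensures that whichever aldehyde reacts first leaves the other poised at the β-carbon.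

**Step 8**
Reactants: 11 (2R,3S,2'R,3'S)-7,7'-bis(benzyloxy)-2,2'-bis[4-(benzyloxy)phenyl]-[3,3'-bichromane]-4,4'-dione
Product: 12 (2R,3S,2'R,3'S)-7,7'-dihydroxy-2,2'-bis(4-hydroxyphenyl)-[3,3'-bichromane]-4,4'-dione
Conditions: H2 (1 atm), 10% Pd/C, THF/MeOH, rt
Reagents that add atoms: none
Why: Catalytic hydrogenolysis of the four benzyl aryl ethers under neutral conditions should be much faster than reduction of the electron-rich aryl ketones or cleavage of the ring C2–O1 bond, and it exposes the base-sensitive free phenolic flavanone to neither acid nor base, so no stereocentre is touched.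

**Compound list**

1 | 4-(benzyloxy)benzaldehyde | O=Cc1ccc(OCc2ccccc2)cc1 | starting material
2 | ethynyltrimethylsilane | C#C[Si](C)(C)C | starting material
3 | (S)-1-[4-(benzyloxy)phenyl]-3-(trimethylsilyl)prop-2-yn-1-ol | O[C@@H](c1ccc(OCc2ccccc2)cc1)C#C[Si](C)(C)C | intermediate
4 | (R)-1-[4-(benzyloxy)phenyl]prop-2-yn-1-ol | O[C@@H](c1ccc(OCc2ccccc2)cc1)C#C | intermediate
5 | 4-(benzyloxy)-2-fluorobenzonitrile | N#Cc1ccc(OCc2ccccc2)cc1F | starting material
6 | 4-(benzyloxy)-2-{[(1R)-1-[4-(benzyloxy)phenyl]prop-2-yn-1-yl]oxy}benzonitrile | N#Cc1ccc(OCc2ccccc2)cc1O[C@@H](c1ccc(OCc2ccccc2)cc1)C#C | intermediate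
7 | 4-(benzyloxy)-2-{[(1S,4S)-1,4-bis[4-(benzyloxy)phenyl]-4-hydroxybut-2-yn-1-yl]oxy}benzonitrile | N#Cc1ccc(OCc2ccccc2)cc1O[C@@H](c1ccc(OCc2ccccc2)cc1)C#C[C@@H](O)c1ccc(OCc2ccccc2)cc1 | intermediate
8 | 2,2'-{[(1S,4S)-1,4-bis[4-(benzyloxy)phenyl]but-2-yne-1,4-diyl]bis(oxy)}bis[4-(benzyloxy)benzonitrile] | N#Cc1ccc(OCc2ccccc2)cc1O[C@@H](c1ccc(OCc2ccccc2)cc1)C#C[C@H](c1ccc(OCc2ccccc2)cc1)Oc1cc(OCc2ccccc2)ccc1C#N | intermediate
9 | 2,2'-{[(1S,4S)-1,4-bis[4-(benzyloxy)phenyl]but-2-yne-1,4-diyl]bis(oxy)}bis[4-(benzyloxy)benzaldehyde] | O=Cc1ccc(OCc2ccccc2)cc1O[C@@H](c1ccc(OCc2ccccc2)cc1)C#C[C@H](c1ccc(OCc2ccccc2)cc1)Oc1cc(OCc2ccccc2)ccc1C=O | intermediate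
10 | (2S,3E)-7-(benzyloxy)-2-[4-(benzyloxy)phenyl]-3-{(2R)-2-[4-(benzyloxy)phenyl]-2-[5-(benzyloxy)-2-formylphenoxy]ethylidene}chroman-4-one | O=C1c2ccc(OCc3ccccc3)cc2O[C@@H](c2ccc(OCc3ccccc3)cc2)/C1=C\[C@H](c1ccc(OCc2ccccc2)cc1)Oc1cc(OCc2ccccc2)ccc1C=O | intermediate (not isolated)
11 | (2R,3S,2'R,3'S)-7,7'-bis(benzyloxy)-2,2'-bis[4-(benzyloxy)phenyl]-[3,3'-bichromane]-4,4'-dione | O=C1c2ccc(OCc3ccccc3)cc2O[C@@H](c2ccc(OCc3ccccc3)cc2)[C@@H]1[C@@H]1C(=O)c2ccc(OCc3ccccc3)cc2O[C@H]1c1ccc(OCc2ccccc2)cc1 | intermediate
12 | (2R,3S,2'R,3'S)-7,7'-dihydroxy-2,2'-bis(4-hydroxyphenyl)-[3,3'-bichromane]-4,4'-dione | O=C1c2ccc(O)cc2O[C@@H](c2ccc(O)cc2)[C@@H]1[C@@H]1C(=O)c2ccc(O)cc2O[C@H]1c1ccc(O)cc1 | target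

**Step count and risks**

Total steps: 8. Longest linear sequence: 8 steps (1 → 3 → 4 → 6 → 7 → 8 → 9 → 11 → 12).

Steps most likely to fail:

1. Step 7 (carries the label). What may go wrong: loss of aryloxide from the propargylic position during the first carbene addition (SN2'-type elimination to an allenyl ketone); base-mediated migration of the exocyclic double bond of 10 into the ring before the second closure; or erosion of the C2 configuration by retro-oxa-Michael ring opening during the DBU equilibration. Fallback with known chemistry: make the C3–C3' bond last by oxidative enolate coupling. It sets out from 1. Claisen–Schmidt condensation of 1 with 1-[4-(benzyloxy)-2-hydroxyphenyl]ethanone (KOH, EtOH, rt) gives (E)-1-[4-(benzyloxy)-2-hydroxyphenyl]-3-[4-(benzyloxy)phenyl]prop-2-en-1-one F1. Oxa-Michael closure (NaOAc, EtOH, reflux) gives racemic 7-(benzyloxy)-2-[4-(benzyloxy)phenyl]chroman-4-one F2. Kinetic resolution by asymmetric transfer hydrogenation (RhCl(Cp*)[TsDPEN], HCO2H/Et3N, with the TsDPEN enantiomer that reduces the (2S)-ketone, taken to be (S,S)) converts the (2S)-enantiomer into the cis-flavan-4-ol and leaves (2R)-7-(benzyloxy)-2-[4-(benzyloxy)phenyl]chroman-4-one F3. F3 is deprotonated with LiN(SiMe3)2 in THF at −78 °C and the lithium enolate is oxidised with CuCl2 to couple two molecules at C3; equilibration of the two α-keto centres then gives 11, where the route is rejoined. Since both halves carry the same fixed (2R) centre, only the C2-symmetric series can form.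

2. Step 5. What may go wrong: base-induced redox or propargyl–allenyl isomerisation of the propargylic alkoxide of 7, or slow arylation of the hindered secondary alkoxide. Fallback: form the second aryl ether under neutral conditions by Mitsunobu inversion, which needs the C4 epimer of 7. It sets out from 6. The alkynylation of step 4 is run with (S,S)-ProPhenol in place of the (R,R)-ligand (Me2Zn, Ph3P=O, toluene, then 1) to give 4-(benzyloxy)-2-{[(1S,4R)-1,4-bis[4-(benzyloxy)phenyl]-4-hydroxybut-2-yn-1-yl]oxy}benzonitrile F4. A Mitsunobu reaction of F4 with 4-(benzyloxy)-2-hydroxybenzonitrile (PPh3, DIAD, toluene, 0 °C) inverts the C4 carbinol centre and should give 8, where the route is rejoined.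

3. Step 3. What may go wrong: deprotonation of the doubly activated propargylic C–H of the product by residual alkoxide, leading to propargyl–allenyl isomerisation or loss of enantiopurity, or competing reaction through the acetylide. Fallback: form the C–O bond by copper-catalysed asymmetric propargylic etherification, which needs only a tertiary amine base and sets the centre from the ligand. It sets out from 4. Acetylation (Ac2O, Et3N, DMAP cat., CH2Cl2, 0 °C) gives (1R)-1-[4-(benzyloxy)phenyl]prop-2-yn-1-yl acetate F5. F5 is treated with 4-(benzyloxy)-2-hydroxybenzonitrile, (CuOTf)2·C6H6 (5 mol%), the enantiomer of 2,6-bis(4-phenyl-4,5-dihydrooxazol-2-yl)pyridine that delivers the (R)-ether (10 mol%) and i-Pr2NEt (1.2 equiv) in CH2Cl2 at −20 °C. The phenol should add to the γ-carbon of the copper allenylidene to give 6, where the route is rejoined; the configuration of F5 is erased in that planar intermediate, so the ligand alone sets the centre.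

**Further compounds**

F1 | step 7 | (E)-1-[4-(benzyloxy)-2-hydroxyphenyl]-3-[4-(benzyloxy)phenyl]prop-2-en-1-one | O=C(/C=C/c1ccc(OCc2ccccc2)cc1)c1ccc(OCc2ccccc2)cc1O
F2 | step 7 | racemic 7-(benzyloxy)-2-[4-(benzyloxy)phenyl]chroman-4-one | O=C1CC(c2ccc(OCc3ccccc3)cc2)Oc2cc(OCc3ccccc3)ccc12
F3 | step 7 | (2R)-7-(benzyloxy)-2-[4-(benzyloxy)phenyl]chroman-4-one | O=C1C[C@H](c2ccc(OCc3ccccc3)cc2)Oc2cc(OCc3ccccc3)ccc12
F4 | step 5 | 4-(benzyloxy)-2-{[(1S,4R)-1,4-bis[4-(benzyloxy)phenyl]-4-hydroxybut-2-yn-1-yl]oxy}benzonitrile | N#Cc1ccc(OCc2ccccc2)cc1O[C@@H](c1ccc(OCc2ccccc2)cc1)C#C[C@H](O)c1ccc(OCc2ccccc2)cc1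
F5 | step 3 | (1R)-1-[4-(benzyloxy)phenyl]prop-2-yn-1-yl acetate | CC(=O)O[C@@H](c1ccc(OCc2ccccc2)cc1)C#C
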